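Ring A of the trans-decalin is cut at C1–C10 and C3–C4: a C1–C2–C3 propane bridge spans the two quaternary carbons that flank C5. What remains of the terpenoid half, ring B with its C7=C8–C9 enone, the C5 stereocentre and C4 with both one-carbon substituents, is (R)-carvone once the isopropenyl group is oxidised to a propanoate. The key step stitches 1-chloro-3-iodopropane in one pot onto this monocyclic keto ester, first at the ketone enolate (C10), then at the ester enolate (C4), setting both quaternary centres and the trans ring fusion. Methylenation, hydroboration and B-alkyl Suzuki coupling with a bromoquinone monoketal, then epoxidation, reduction and ketal hydrolysis finish the synthesis.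

Key step: step 5

Remark on numbering: the decalin carbons are numbered as in drimane (C1 to C10; C11 is the CH2 on C9). In the oxygenated six-membered ring C1′ is the ketone carbon of the target, C2′ carries the methyl group, C4′ the hydroxyl group, C5′ is the quaternary epoxide carbon and C6′ the epoxide CH.

Step 1
Reactants: 1 (R)-(−)-carvone
Product: 2 (5R)-2,6-dimethyl-5-(prop-1-en-2-yl)cyclohex-2-en-1-one (6-methylcarvone as a mixture of C6 epimers)
Conditions: LiN(iPr)2, THF, −78 °C; MeI, −78 → 0 °C
Reagents that add atoms: iodomethane, CI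
Why: Kinetic α′-deprotonation of the enone and SN2 methylation of the lithium enolate (enolate alkylation) install the future C10 methyl group; the new centre is formed as an epimer mixture, which is of no consequence because this carbon becomes an enolate carbon again in step 5.

Step 2
Reactants: 2 (5R)-2,6-dimethyl-5-(prop-1-en-2-yl)cyclohex-2-en-1-one
Product: 3 (5R)-2,6-dimethyl-5-(2-methyloxiran-2-yl)cyclohex-2-en-1-one (epimer mixture at C6 and at the oxirane carbon)
Conditions: mCPBA, NaHCO3, CH2Cl2, 0 °C
Reagents that add atoms: 3-chloroperoxybenzoic acid, OOC(=O)c1cccc(Cl)c1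
Why: Prilezhaev epoxidation should take place only at the electron-rich 1,1-disubstituted alkene and not at the electron-poor enone C=C; the oxirane centre is not controlled and need not be, as this carbon is made planar again in step 5.

Step 3
Reactants: 3 (5R)-2,6-dimethyl-5-(2-methyloxiran-2-yl)cyclohex-2-en-1-one
Product: 4 2-[(1S)-2,4-dimethyl-3-oxocyclohex-4-en-1-yl]propanal (epimer mixture at ring C2 and at the aldehyde α-carbon)
Conditions: ZnBr2 (cat.), toluene, 25 → 60 °C
Reagents that add atoms: none
Why: Meinwald rearrangement: ZnBr2 opens the 2,2-disubstituted epoxide at its tertiary carbon and a 1,2-hydride shift gives the α-branched aldehyde; the new α-centre is an inconsequential epimer mixture.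

Step 4
Reactants: 4 2-[(1S)-2,4-dimethyl-3-oxocyclohex-4-en-1-yl]propanal
Product: 6 methyl 2-[(1R)-2,4-dimethyl-3-oxocyclohex-4-en-1-yl]propanoate, via carboxylic acid 5 (not isolated)
Conditions: NaClO2, NaH2PO4, 2-methyl-2-butene, t-BuOH/H2O, 0 → 25 °C; then MeI, K2CO3, DMF, 25 °C
Reagents that add atoms: sodium chlorite, [Na+].[O-]Cl=O; iodomethane, CI
Why: Pinnick oxidation of the aldehyde followed by SN2 O-methylation of the carboxylate gives the ester without touching the enone or creating a stereocentre.

Step 5
Reactants: 6 methyl 2-[(1R)-2,4-dimethyl-3-oxocyclohex-4-en-1-yl]propanoate; 7 1-chloro-3-iodopropane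
Product: 9 methyl (1R,4aS,8aR)-1,4a,6-trimethyl-5-oxo-1,2,3,4,4a,5,8,8a-octahydronaphthalene-1-carboxylate, via chloropropyl ketone 8 (not isolated)
Conditions: LiN(iPr)2 (1.05 equiv), THF, −78 °C; 7 (1.2 equiv), DMPU, −78 → −20 °C; then LiN(iPr)2 (1.3 equiv), −78 → 25 °C
Reagents that add atoms: none
Why: LiN(iPr)2 deprotonates the ketone of 6 kinetically at its only enolisable α-position (C10) and the cross-conjugated lithium enolate is alkylated by the iodide end of 7 on the face opposite to the C5 side chain (the usual course for 6-alkylcarvone enolates), which puts the new CH2 (C1) trans and the methyl group cis to that side chain and fixes C10; the second charge of base forms the ester enolate, whose C4 displaces the primary chloride in a 6-exo-tet SN2 closure of ring A. The closest known reaction type is the annulation of carbonyl dianion equivalents with α,ω-dihalides by two enolate alkylations, the second one intramolecular. In the ring closure allylic 1,3-strain keeps the C5–H bond eclipsed with the enolate C=C bond and the tether allows attack only from the C10 side, so that at C4 the methyl group becomes axial (β) and the ester equatorial (α), and ring A is trans-fused because C1 and C4 are trans on ring B. Both epimeric centres of 6 (C10 and C4) are planar enolate carbons in this step, so the diastereomer mixture made in steps 1 to 4 should converge to one product. The step needs C10 to react before C4 and the ester to be enolised in preference to the γ-position (C6) of the enone: the first is secured by adding the base in two portions (the ketone α-proton is the more acidic one), the second by the kinetic, carbonyl-directed deprotonation of the ester at −78 °C and the fast intramolecular alkylation.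

Step 6
Reactants: 9 methyl (1R,4aS,8aR)-1,4a,6-trimethyl-5-oxo-1,2,3,4,4a,5,8,8a-octahydronaphthalene-1-carboxylate
Product: 10 methyl (1R,4aS,8aR)-1,4a,6-trimethyl-5-methylidene-1,2,3,4,4a,5,8,8a-octahydronaphthalene-1-carboxylate
Conditions: Zn, CH2Br2, TiCl4, THF/CH2Cl2, 0 → 25 °C
Reagents that add atoms: dibromomethane, BrCBr
Why: Takai–Lombardo methylenation: the non-basic gem-dimetallic CH2 reagent converts the hindered enone carbonyl (C9) into the exocyclic alkene whose CH2 becomes C11 and leaves the ester alone; no stereocentre is formed.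

Step 7
Reactants: 10 methyl (1R,4aS,8aR)-1,4a,6-trimethyl-5-methylidene-1,2,3,4,4a,5,8,8a-octahydronaphthalene-1-carboxylate
Product: 11 [(1R,4aS,8aR)-1,4a,6-trimethyl-5-methylidene-1,2,3,4,4a,5,8,8a-octahydronaphthalen-1-yl]methanol
Conditions: LiAlH4, THF, 0 °C
Reagents that add atoms: none
Why: Hydride reduction of the ester with LiAlH4 gives the 4α-hydroxymethyl group of the target; the conjugated diene and all stereocentres are unaffected.

Step 8
Reactants: 12 4-methoxy-3-methylphenol
Product: 13 2-bromo-4-methoxy-5-methylphenol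
Conditions: NBS, MeCN, 0 °C
Reagents that add atoms: N-bromosuccinimide, O=C1CCC(=O)N1Br
Why: Electrophilic aromatic bromination: the hydroxyl group directs to its free ortho position that is also para to the methyl group, the other ortho position being flanked by OH and CH3.

Step 9
Reactants: 13 2-bromo-4-methoxy-5-methylphenol
Product: 14 2-bromo-4,4-dimethoxy-5-methylcyclohexa-2,5-dien-1-one
Conditions: PhI(OAc)2, MeOH, 0 °C
Reagents that add atoms: methanol, CO
Why: Oxidative dearomatisation of the para-methoxyphenol by PhI(OAc)2 in methanol (quinone monoketal formation) turns the phenol carbon into the ketone and the methoxy-bearing carbon into the dimethyl ketal, which fixes the regiochemistry of all later steps on this ring.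

Step 10
Reactants: 11 [(1R,4aS,8aR)-1,4a,6-trimethyl-5-methylidene-1,2,3,4,4a,5,8,8a-octahydronaphthalen-1-yl]methanol; 14 2-bromo-4,4-dimethoxy-5-methylcyclohexa-2,5-dien-1-one
Product: 16 2-{[(1S,4aR,5R,8aR)-5-(hydroxymethyl)-2,5,8a-trimethyl-1,4,4a,5,6,7,8,8a-octahydronaphthalen-1-yl]methyl}-4,4-dimethoxy-5-methylcyclohexa-2,5-dien-1-one, via alkylborane 15 (not isolated)
Conditions: 9-BBN dimer (1.3 equiv), THF, 0 → 25 °C; then 14, Pd(dppf)Cl2 (5 mol%), AsPh3, Cs2CO3, DMF/H2O, 25 °C
Reagents that add atoms: none
Why: Hydroboration with 9-BBN should occur at the less hindered exocyclic C9=C11 bond of the diene from the α face (opposite the axial C10 methyl group), placing boron on C11 and hydrogen on C9 (9α-H; the free hydroxyl is carried as its borinate), and the primary alkylborane then enters a B-alkyl Suzuki–Miyaura coupling with the α-bromo enone unit of 14, which adds readily to zerovalent palladium.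

Step 11
Reactants: 16 2-{[(1S,4aR,5R,8aR)-5-(hydroxymethyl)-2,5,8a-trimethyl-1,4,4a,5,6,7,8,8a-octahydronaphthalen-1-yl]methyl}-4,4-dimethoxy-5-methylcyclohexa-2,5-dien-1-one
Product: 17 (1R,6S)-1-{[(1S,4aR,5R,8aR)-5-(hydroxymethyl)-2,5,8a-trimethyl-1,4,4a,5,6,7,8,8a-octahydronaphthalen-1-yl]methyl}-5,5-dimethoxy-4-methyl-7-oxabicyclo[4.1.0]hept-3-en-2-one
Conditions: t-BuOOH, NaOH (aq.), N-benzylcinchonidinium or N-benzylcinchoninium chloride (10 mol%, the one that delivers the (1R,6S)-epoxide), toluene, 0 → 25 °C
Reagents that add atoms: tert-butyl hydroperoxide, CC(C)(C)OO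
Why: Weitz–Scheffer nucleophilic epoxidation under chiral phase-transfer catalysis: the peroxide anion adds to the unsubstituted β-carbon C6′ (the other β-carbon carries the methyl group), so only the C5′=C6′ bond should be epoxidised, and the face is chosen by the chiral ammonium ion pair (which of the two pseudoenantiomeric salts is the matching catalyst is found by trial), the remote decalin exerting little bias and any minor diastereomer being separable.

Step 12
Reactants: 17 (1R,6S)-1-{[(1S,4aR,5R,8aR)-5-(hydroxymethyl)-2,5,8a-trimethyl-1,4,4a,5,6,7,8,8a-octahydronaphthalen-1-yl]methyl}-5,5-dimethoxy-4-methyl-7-oxabicyclo[4.1.0]hept-3-en-2-one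
Product: 18 (1S,2R,6S)-1-{[(1S,4aR,5R,8aR)-5-(hydroxymethyl)-2,5,8a-trimethyl-1,4,4a,5,6,7,8,8a-octahydronaphthalen-1-yl]methyl}-5,5-dimethoxy-4-methyl-7-oxabicyclo[4.1.0]hept-3-en-2-ol
Conditions: i-Bu2AlH (3 equiv), CH2Cl2, −78 °C
Reagents that add atoms: none
Why: Hydride 1,2-reduction of the epoxy enone carbonyl: the hydride should reach C4′ from the face of the epoxide oxygen (aluminium bound to that oxygen) and away from the bulky CH2-decalin group on the adjacent quaternary C5′, which sets the hydroxyl group trans to the epoxide as in the target.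

Step 13
Reactants: 18 (1S,2R,6S)-1-{[(1S,4aR,5R,8aR)-5-(hydroxymethyl)-2,5,8a-trimethyl-1,4,4a,5,6,7,8,8a-octahydronaphthalen-1-yl]methyl}-5,5-dimethoxy-4-methyl-7-oxabicyclo[4.1.0]hept-3-en-2-ol
Product: 19 epoxypholamin B, (1S,5R,6S)-5-hydroxy-6-{[(1S,4aR,5R,8aR)-5-(hydroxymethyl)-2,5,8a-trimethyl-1,4,4a,5,6,7,8,8a-octahydronaphthalen-1-yl]methyl}-3-methyl-7-oxabicyclo[4.1.0]hept-3-en-2-one
Conditions: 48% aq. HF, MeCN, 0 → 25 °C
Reagents that add atoms: water, O
Why: Acid hydrolysis of the dimethyl ketal (acetal hydrolysis) unveils the C1′ enone carbonyl under conditions that the epoxy alcohol should tolerate; no stereocentre is affected.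

Compound list
1 | (R)-(−)-carvone | CC1=CC[C@@H](C(C)=C)CC1=O | starting material
2 | (5R)-2,6-dimethyl-5-(prop-1-en-2-yl)cyclohex-2-en-1-one (C6 epimers) | CC1=CC[C@@H](C(C)=C)C(C)C1=O | intermediate
3 | (5R)-2,6-dimethyl-5-(2-methyloxiran-2-yl)cyclohex-2-en-1-one (epimers at C6 and at the oxirane carbon) | CC1=CC[C@@H](C2(C)CO2)C(C)C1=O | intermediate
4 | 2-[(1S)-2,4-dimethyl-3-oxocyclohex-4-en-1-yl]propanal (epimers at ring C2 and at the α-carbon) | CC1=CC[C@@H](C(C)C=O)C(C)C1=O | intermediate
5 | 2-[(1R)-2,4-dimethyl-3-oxocyclohex-4-en-1-yl]propanoic acid (same epimer mixture) | CC1=CC[C@@H](C(C)C(O)=O)C(C)C1=O | intermediate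
6 | methyl 2-[(1R)-2,4-dimethyl-3-oxocyclohex-4-en-1-yl]propanoate (same epimer mixture) | CC1=CC[C@@H](C(C)C(=O)OC)C(C)C1=O | intermediate
7 | 1-chloro-3-iodopropane | ClCCCI | starting material
8 | methyl 2-[(1S,2S)-2-(3-chloropropyl)-2,4-dimethyl-3-oxocyclohex-4-en-1-yl]propanoate (chloropropyl trans to the side chain; α-carbon epimers) | CC1=CC[C@@H](C(C)C(=O)OC)[C@](C)(CCCCl)C1=O | intermediate
9 | methyl (1R,4aS,8aR)-1,4a,6-trimethyl-5-oxo-1,2,3,4,4a,5,8,8a-octahydronaphthalene-1-carboxylate (trans-decalin; 4α-CO2Me, 4β-CH3, 5α-H, 10β-CH3, 7-en-9-one) | O=C1C(C)=CC[C@H]2[C@](C)(C(=O)OC)CCC[C@]12C | intermediate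
10 | methyl (1R,4aS,8aR)-1,4a,6-trimethyl-5-methylidene-1,2,3,4,4a,5,8,8a-octahydronaphthalene-1-carboxylate | C=C1C(C)=CC[C@H]2[C@](C)(C(=O)OC)CCC[C@]12C | intermediate
11 | [(1R,4aS,8aR)-1,4a,6-trimethyl-5-methylidene-1,2,3,4,4a,5,8,8a-octahydronaphthalen-1-yl]methanol | C=C1C(C)=CC[C@H]2[C@](C)(CO)CCC[C@]12C | intermediate
12 | 4-methoxy-3-methylphenol | Cc1cc(O)ccc1OC | starting material
13 | 2-bromo-4-methoxy-5-methylphenol | Cc1cc(O)c(Br)cc1OC | intermediate
14 | 2-bromo-4,4-dimethoxy-5-methylcyclohexa-2,5-dien-1-one | CC1=CC(=O)C(Br)=CC1(OC)OC | intermediate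
15 | B-alkyl-9-BBN at C11 of the decalin (9α-H), the hydroxyl group as its 9-BBN borinate | B1(C[C@H]2C(C)=CC[C@H]3[C@](C)(COB4C5CCCC4CCC5)CCC[C@]23C)C6CCCC1CCC6 | intermediate
16 | 2-{[(1S,4aR,5R,8aR)-5-(hydroxymethyl)-2,5,8a-trimethyl-1,4,4a,5,6,7,8,8a-octahydronaphthalen-1-yl]methyl}-4,4-dimethoxy-5-methylcyclohexa-2,5-dien-1-one | O=C1C=C(C)C(OC)(OC)C=C1C[C@H]2C(C)=CC[C@H]3[C@](C)(CO)CCC[C@]23C | intermediate
17 | (1R,6S)-1-{[(1S,4aR,5R,8aR)-5-(hydroxymethyl)-2,5,8a-trimethyl-1,4,4a,5,6,7,8,8a-octahydronaphthalen-1-yl]methyl}-5,5-dimethoxy-4-methyl-7-oxabicyclo[4.1.0]hept-3-en-2-one | CC1=CC(=O)[C@]2(C[C@H]3C(C)=CC[C@H]4[C@](C)(CO)CCC[C@]34C)O[C@@H]2C1(OC)OC | intermediate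
18 | (1S,2R,6S)-1-{[(1S,4aR,5R,8aR)-5-(hydroxymethyl)-2,5,8a-trimethyl-1,4,4a,5,6,7,8,8a-octahydronaphthalen-1-yl]methyl}-5,5-dimethoxy-4-methyl-7-oxabicyclo[4.1.0]hept-3-en-2-ol (hydroxyl trans to the epoxide) | CC1=C[C@@H](O)[C@]2(C[C@H]3C(C)=CC[C@H]4[C@](C)(CO)CCC[C@]34C)O[C@@H]2C1(OC)OC | intermediate
19 | epoxypholamin B | CC1=C[C@@H](O)[C@]2(C[C@H]3C(C)=CC[C@H]4[C@](C)(CO)CCC[C@]34C)O[C@@H]2C1=O | target

Total step count: 13. Longest linear sequence: 11 steps (steps 1 to 7 and 10 to 13, from (R)-carvone); steps 8 and 9 make the coupling partner 14.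

Steps most likely to fail

Step 5 (key step). The danger is a proton transfer: after the first alkylation the second charge of base, or the ester enolate once it has formed, may take a γ-proton (C6) of the enone instead of leading to ring closure. The resulting dienolate can alkylate at C8 or stay uncyclised, and the slow displacement of chloride gives this side path time. Fallback, from 6 back to 9: the first alkylation is run on its own and chloropropyl ketone 8 is isolated. Its enone carbonyl is taken out of play by Luche reduction (NaBH4, CeCl3·7H2O, MeOH) to the allylic alcohol F1, which is silylated (TBSOTf, 2,6-lutidine) to the silyl ether F2. With no enone left, LiN(iPr)2 in THF/DMPU can only form the ester enolate, which closes ring A to the bicyclic silyl ether F3. Bu4NF then gives the bicyclic allylic alcohol F4, and Dess–Martin periodinane returns enone 9.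

Step 11. The danger is poor facial selectivity: the ion-pair-controlled peroxide addition next to the hindered α-substituent may not discriminate well between the two faces of the dienone, so much material would be lost as the wrong epoxide diastereomer. Fallback, from 16 back to 19: ketal exchange with (2R,4R)-pentane-2,4-diol (PPTS, benzene, 60 °C) gives the dioxane ketal F5. This is epoxidised under auxiliary control with Ph3COOH and KN(SiMe3)2, the axial methyl group of the dioxane chair shielding one face, to the epoxy ketal F6. Reduction with i-Bu2AlH gives the epoxy alcohol F7, and aqueous HF in MeCN releases 19. The enantiomeric diol would be used should the auxiliary shield the wrong face.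

Step 12. The danger is again facial selectivity: the hydride may attack anti to the epoxide C–O bond (polar Felkin–Anh preference) instead of being delivered from the epoxide face, which places the hydroxyl group cis to the epoxide. Fallback, from 17 back to 18: the cis epoxy alcohol F8 is then made on purpose (NaBH4, CeCl3·7H2O, MeOH, −78 °C). It is inverted at C4′ by Mitsunobu reaction (4-nitrobenzoic acid, PPh3, DIAD) to the 4-nitrobenzoate F9, whose methanolysis (K2CO3, MeOH) gives 18. The neopentyl primary alcohol is a poor Mitsunobu substrate, and any ester formed there would be cleaved in the same methanolysis.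

Further compounds
F1 | step 5 | methyl 2-[(1S,2S)-2-(3-chloropropyl)-3-hydroxy-2,4-dimethylcyclohex-4-en-1-yl]propanoate (carbinol configuration not defined) | CC1=CC[C@@H](C(C)C(=O)OC)[C@](C)(CCCCl)C1O
F2 | step 5 | tert-butyldimethylsilyl ether of F1 | CC1=CC[C@@H](C(C)C(=O)OC)[C@](C)(CCCCl)C1O[Si](C)(C)C(C)(C)C
F3 | step 5 | methyl (1R,4aS,8aR)-5-[tert-butyl(dimethyl)silyl]oxy-1,4a,6-trimethyl-1,2,3,4,4a,5,8,8a-octahydronaphthalene-1-carboxylate | CC(C)(C)[Si](C)(C)OC1C(C)=CC[C@H]2[C@](C)(C(=O)OC)CCC[C@]12C
F4 | step 5 | methyl (1R,4aS,8aR)-5-hydroxy-1,4a,6-trimethyl-1,2,3,4,4a,5,8,8a-octahydronaphthalene-1-carboxylate | OC1C(C)=CC[C@H]2[C@](C)(C(=O)OC)CCC[C@]12C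
F5 | step 11 | analogue of 16 with the dimethyl ketal replaced by the cyclic ketal of (2R,4R)-pentane-2,4-diol | O=C1C=C(C)C2(O[C@H](C)C[C@@H](C)O2)C=C1C[C@H]3C(C)=CC[C@H]4[C@](C)(CO)CCC[C@]34C
F6 | step 11 | C5′–C6′ epoxide of F5, configured as in 17 | CC1=CC(=O)[C@]2(C[C@H]3C(C)=CC[C@H]4[C@](C)(CO)CCC[C@]34C)O[C@@H]2C15O[C@H](C)C[C@@H](C)O5
F7 | step 11 | C4′ alcohol from F6, configured as in 18 | CC1=C[C@@H](O)[C@]2(C[C@H]3C(C)=CC[C@H]4[C@](C)(CO)CCC[C@]34C)O[C@@H]2C15O[C@H](C)C[C@@H](C)O5
F8 | step 12 | C4′ epimer of 18 (hydroxyl cis to the epoxide) | CC1=C[C@H](O)[C@]2(C[C@H]3C(C)=CC[C@H]4[C@](C)(CO)CCC[C@]34C)O[C@@H]2C1(OC)OC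
F9 | step 12 | 4-nitrobenzoate of 18 at the C4′ oxygen | CC1=C[C@@H](OC(=O)c5ccc(cc5)[N+](=O)[O-])[C@]2(C[C@H]3C(C)=CC[C@H]4[C@](C)(CO)CCC[C@]34C)O[C@@H]2C1(OC)OC
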